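The dihydrofuran ring is disconnected at the O1–C2 bond. The aryl ring on C2 carries an oxygen at C4′, para to C2, so as a free phenol it can be oxidised to a p-quinone methide in which C2 is the exocyclic carbon; the hydroxyl oxygen on C7a of ring A (the benzo ring) then adds to C2. In one operation this oxidation of a benzylic CH2 forms O1–C2, closes the five-membered ring and sets C2 trans to the C3 methyl group. The precursor is an (S)-1,2-diarylpropane with both phenols free: a 5-bromo-2-hydroxy-4-methoxyphenyl group on the stereocentre and a 4-hydroxy-3,5-dimethoxyphenyl group on the CH2; the bromine later becomes the (E)-propenyl group.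

Key step: step 10

Assumption: in step 8 the (R)-configured ligand is named by analogy with the hydrogenation of (E)-α-methylstilbene; if the ortho-benzyloxy group reverses the sense of induction, the antipodal ligand is used without other change.

Step 1
Reactants: 1 paeonol, 1-(2-hydroxy-4-methoxyphenyl)ethan-1-one
Product: 2 1-(5-bromo-2-hydroxy-4-methoxyphenyl)ethan-1-one
Conditions: NBS (1.05 equiv), MeCN, 0 °C to rt
Reagents that add atoms: N-bromosuccinimide, O=C1CCC(=O)N1Br
Why: Electrophilic aromatic bromination; C5 is para to the hydroxyl and ortho to the methoxy group and is less hindered than C3 between the two oxygens, so monobromination should occur at C5.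

Step 2
Reactants: 2 1-(5-bromo-2-hydroxy-4-methoxyphenyl)ethan-1-one
Product: 3 1-[2-(benzyloxy)-5-bromo-4-methoxyphenyl]ethan-1-one
Conditions: BnBr (1.2 equiv), K2CO3 (2 equiv), DMF, 60 °C
Reagents that add atoms: benzyl bromide, BrCc1ccccc1
Why: Williamson ether synthesis; a benzyl ether is chosen because, unlike a silyl or acyl group, it cannot migrate to the neighbouring alkoxide in step 6, and it survives the acid of step 7 and the hydrogenation of step 8.

Step 3
Reactants: 4 syringaldehyde, 4-hydroxy-3,5-dimethoxybenzaldehyde
Product: 5 4-(benzyloxy)-3,5-dimethoxybenzaldehyde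
Conditions: BnBr (1.2 equiv), K2CO3 (2 equiv), DMF, rt to 50 °C
Reagents that add atoms: benzyl bromide, BrCc1ccccc1
Why: Williamson ether synthesis of the phenoxide, which masks the acidic hydroxyl before the organomagnesium chemistry.

Step 4
Reactants: 5 4-(benzyloxy)-3,5-dimethoxybenzaldehyde
Product: 6 [4-(benzyloxy)-3,5-dimethoxyphenyl]methanol
Conditions: NaBH4 (0.6 equiv), MeOH/THF, 0 °C
Reagents that add atoms: none
Why: Hydride reduction of an aryl aldehyde to the benzylic alcohol; nothing else in the molecule is reducible by NaBH4.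

Step 5
Reactants: 6 [4-(benzyloxy)-3,5-dimethoxyphenyl]methanol
Product: 7 2-(benzyloxy)-5-(chloromethyl)-1,3-dimethoxybenzene
Conditions: SOCl2 (1.2 equiv), CH2Cl2, 0 °C to rt; used without storage
Reagents that add atoms: thionyl chloride, O=S(Cl)Cl
Why: Chlorodehydroxylation through the chlorosulfite ester, which is fast for an electron-rich benzylic alcohol and leaves the aryl ethers intact.

Step 6
Reactants: 7 2-(benzyloxy)-5-(chloromethyl)-1,3-dimethoxybenzene; 3 1-[2-(benzyloxy)-5-bromo-4-methoxyphenyl]ethan-1-one
Product: 9 racemic 2-[2-(benzyloxy)-5-bromo-4-methoxyphenyl]-1-[4-(benzyloxy)-3,5-dimethoxyphenyl]propan-2-ol, via benzylic Grignard reagent 8 (not isolated)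
Conditions: Mg turnings (3 equiv, activated by 1,2-dibromoethane), THF, 0 °C, slow addition of 7 at high dilution; then 3 (0.7 equiv), THF, −20 °C to rt; aq. NH4Cl
Reagents that add atoms: none
Why: Grignard formation and 1,2-addition to the aryl methyl ketone; slow addition at 0 °C limits Wurtz coupling, the aryl bromide does not exchange with a benzylic Grignard reagent at this temperature, and the racemic carbinol centre is removed in step 7.

Step 7
Reactants: 9 racemic 2-[2-(benzyloxy)-5-bromo-4-methoxyphenyl]-1-[4-(benzyloxy)-3,5-dimethoxyphenyl]propan-2-ol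
Product: 10 (E)-2-[2-(benzyloxy)-5-bromo-4-methoxyphenyl]-1-[4-(benzyloxy)-3,5-dimethoxyphenyl]prop-1-ene
Conditions: p-TsOH·H2O (5 mol %), toluene, 4 Å molecular sieves, 80 °C; recrystallisation
Reagents that add atoms: none
Why: Acid-catalysed E1 dehydration through the tertiary benzylic cation is reversible, so the mixture should settle on the conjugated trisubstituted alkene with the two aryl groups trans, and recrystallisation should remove residual Z and 1,1-disubstituted isomers.

Step 8
Reactants: 10 (E)-2-[2-(benzyloxy)-5-bromo-4-methoxyphenyl]-1-[4-(benzyloxy)-3,5-dimethoxyphenyl]prop-1-ene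
Product: 11 (S)-2-[2-(benzyloxy)-5-bromo-4-methoxyphenyl]-1-[4-(benzyloxy)-3,5-dimethoxyphenyl]propane
Conditions: [Ir(cod)(L)]BArF (2 mol %; L = (R)-4-tert-butyl-2-[2-(di-o-tolylphosphanyl)phenyl]-4,5-dihydrooxazole, BArF = tetrakis[3,5-bis(trifluoromethyl)phenyl]borate), H2 (50 bar), CH2Cl2, rt
Reagents that add atoms: none
Why: Iridium–N,P-catalysed asymmetric hydrogenation of an unfunctionalised trisubstituted alkene, the substrate class for which these catalysts were developed; the chiral ligand selects the alkene face and so sets the methyl-bearing stereocentre as S, and the cationic iridium catalyst should not touch the aryl bromide or the benzyl ethers.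

Step 9
Reactants: 11 (S)-2-[2-(benzyloxy)-5-bromo-4-methoxyphenyl]-1-[4-(benzyloxy)-3,5-dimethoxyphenyl]propane
Product: 12 (S)-4-[2-(5-bromo-2-hydroxy-4-methoxyphenyl)propyl]-2,6-dimethoxyphenol
Conditions: BCl3 (1 M in CH2Cl2, 5 equiv), pentamethylbenzene (6 equiv), CH2Cl2, −78 °C; then MeOH; product kept under argon
Reagents that add atoms: none
Why: Lewis-acid cleavage of aryl benzyl ethers with pentamethylbenzene as Friedel–Crafts scavenger for the benzyl cations; at −78 °C the methyl ethers, the aryl bromide (which hydrogenolysis would endanger) and the non-ionisable stereocentre should be untouched.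

Step 10
Reactants: 12 (S)-4-[2-(5-bromo-2-hydroxy-4-methoxyphenyl)propyl]-2,6-dimethoxyphenol
Product: 14 4-[(2R,3R)-5-bromo-6-methoxy-3-methyl-2,3-dihydro-1-benzofuran-2-yl]-2,6-dimethoxyphenol, via p-quinone methide 13 (not isolated)
Conditions: Ag2O (1.1–1.2 equiv), CH2Cl2 (0.01 M), rt, dark, argon; filtration through Celite
Reagents that add atoms: none
Why: Ag2O removes two electrons and two protons from the 2,6-dimethoxyphenol through its phenoxyl radical to give p-quinone methide 13, whose exocyclic carbon is the future C2, and the ring A hydroxyl adds to that carbon in a 1,6-conjugate addition that restores the aromatic ring. The closest known reaction type is the oxidation of 4-alkyl-2,6-dimethoxyphenols to p-quinone methides by Ag2O or DDQ and their capture by phenols, which is the ring-closing event in oxidative 8–5′ coupling of propenylphenols and in the oxidative cyclisation of 2′-hydroxyisoflavans to pterocarpans. The dihydrofuran ring closes by 5-exo-trig attack of oxygen on the methide carbon. C2 is controlled by the existing C3 centre: the aryl group takes the face anti to the C3 methyl in the closing transition state, and since the product keeps the 4′-phenol a cis isomer can reopen to 13 and close again, so the trans (2R,3R) isomer should result, C3 being untouched and changing its descriptor from S to R only because C2 gains oxygen. Two selectivities are needed: oxidation of the dimethoxyphenol and not of the ring A phenol, secured by the two ortho methoxy groups on the one and the para bromine on the other and by an oxidant that acts at O–H and not at the C3–H bond, and ring closure faster than tautomerisation of 13 to the stilbene, secured by the nucleophile sitting three atoms from the methide carbon and by neutral, dilute conditions. The oxidant is held near one equivalent because the product is still a phenol and could be oxidised on to the benzofuran.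

Step 11
Reactants: 14 4-[(2R,3R)-5-bromo-6-methoxy-3-methyl-2,3-dihydro-1-benzofuran-2-yl]-2,6-dimethoxyphenol
Product: 15 (2R,3R)-5-bromo-6-methoxy-3-methyl-2-(3,4,5-trimethoxyphenyl)-2,3-dihydro-1-benzofuran
Conditions: MeI (3 equiv), K2CO3 (2 equiv), acetone, rt to 40 °C
Reagents that add atoms: iodomethane, CI
Why: Williamson methylation of the only remaining hydroxyl; mild carbonate base and fast trapping of the phenoxide keep ring opening to the quinone methide from competing, and once methylated the ring can no longer open.

Step 12
Reactants: 15 (2R,3R)-5-bromo-6-methoxy-3-methyl-2-(3,4,5-trimethoxyphenyl)-2,3-dihydro-1-benzofuran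
Product: 16 (2R,3R)-6-methoxy-3-methyl-5-[(E)-prop-1-en-1-yl]-2-(3,4,5-trimethoxyphenyl)-2,3-dihydro-1-benzofuran
Conditions: (E)-prop-1-enylboronic acid pinacol ester (1.5 equiv), Pd(OAc)2 (5 mol %), SPhos (2-dicyclohexylphosphino-2′,6′-dimethoxybiphenyl, 10 mol %), K3PO4 (3 equiv), toluene/H2O 10:1, 80 °C
Reagents that add atoms: (E)-4,4,5,5-tetramethyl-2-(prop-1-en-1-yl)-1,3,2-dioxaborolane, C/C=C/B1OC(C)(C)C(C)(C)O1
Why: Suzuki–Miyaura coupling; zerovalent palladium with an electron-rich biarylphosphine inserts into the hindered, electron-rich C5–Br bond, transmetallation and reductive elimination keep the (E) geometry of the alkenylboronate, and neither stereocentre is labile under these conditions.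

Compound list
1 | paeonol, 1-(2-hydroxy-4-methoxyphenyl)ethan-1-one | CC(=O)c1ccc(OC)cc1O | starting material
2 | 1-(5-bromo-2-hydroxy-4-methoxyphenyl)ethan-1-one | CC(=O)c1cc(Br)c(OC)cc1O | intermediate
3 | 1-[2-(benzyloxy)-5-bromo-4-methoxyphenyl]ethan-1-one | CC(=O)c1cc(Br)c(OC)cc1OCc1ccccc1 | intermediate
4 | syringaldehyde, 4-hydroxy-3,5-dimethoxybenzaldehyde | COc1cc(C=O)cc(OC)c1O | starting material
5 | 4-(benzyloxy)-3,5-dimethoxybenzaldehyde | COc1cc(C=O)cc(OC)c1OCc1ccccc1 | intermediate
6 | [4-(benzyloxy)-3,5-dimethoxyphenyl]methanol | COc1cc(CO)cc(OC)c1OCc1ccccc1 | intermediate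
7 | 2-(benzyloxy)-5-(chloromethyl)-1,3-dimethoxybenzene | COc1cc(CCl)cc(OC)c1OCc1ccccc1 | intermediate
8 | [4-(benzyloxy)-3,5-dimethoxybenzyl]magnesium chloride (formed in the flask) | COc1cc(C[Mg]Cl)cc(OC)c1OCc1ccccc1 | intermediate
9 | racemic 2-[2-(benzyloxy)-5-bromo-4-methoxyphenyl]-1-[4-(benzyloxy)-3,5-dimethoxyphenyl]propan-2-ol | CC(O)(Cc1cc(OC)c(OCc2ccccc2)c(OC)c1)c1cc(Br)c(OC)cc1OCc1ccccc1 | intermediate
10 | (E)-2-[2-(benzyloxy)-5-bromo-4-methoxyphenyl]-1-[4-(benzyloxy)-3,5-dimethoxyphenyl]prop-1-ene | C/C(=C\c1cc(OC)c(OCc2ccccc2)c(OC)c1)c1cc(Br)c(OC)cc1OCc1ccccc1 | intermediate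
11 | (S)-2-[2-(benzyloxy)-5-bromo-4-methoxyphenyl]-1-[4-(benzyloxy)-3,5-dimethoxyphenyl]propane | C[C@@H](Cc1cc(OC)c(OCc2ccccc2)c(OC)c1)c1cc(Br)c(OC)cc1OCc1ccccc1 | intermediate
12 | (S)-4-[2-(5-bromo-2-hydroxy-4-methoxyphenyl)propyl]-2,6-dimethoxyphenol | C[C@@H](Cc1cc(OC)c(O)c(OC)c1)c1cc(Br)c(OC)cc1O | intermediate
13 | 4-[(2S)-2-(5-bromo-2-hydroxy-4-methoxyphenyl)propylidene]-2,6-dimethoxycyclohexa-2,5-dien-1-one (formed in the flask) | C[C@@H](C=C1C=C(OC)C(=O)C(OC)=C1)c1cc(Br)c(OC)cc1O | intermediate
14 | 4-[(2R,3R)-5-bromo-6-methoxy-3-methyl-2,3-dihydro-1-benzofuran-2-yl]-2,6-dimethoxyphenol | Brc1cc2c(cc1OC)O[C@@H](c1cc(OC)c(O)c(OC)c1)[C@@H]2C | intermediate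
15 | (2R,3R)-5-bromo-6-methoxy-3-methyl-2-(3,4,5-trimethoxyphenyl)-2,3-dihydro-1-benzofuran | Brc1cc2c(cc1OC)O[C@@H](c1cc(OC)c(OC)c(OC)c1)[C@@H]2C | intermediate
16 | (2R,3R)-6-methoxy-3-methyl-5-[(E)-prop-1-en-1-yl]-2-(3,4,5-trimethoxyphenyl)-2,3-dihydro-1-benzofuran | C/C=C/c1cc2c(cc1OC)O[C@@H](c1cc(OC)c(OC)c(OC)c1)[C@@H]2C | target

Total step count: 12. Longest linear sequence: 10 steps (steps 3 to 12, from syringaldehyde); the paeonol branch (steps 1 and 2) joins at step 6.

Steps most likely to fail

Step 10. The quinone methide may lose the C3 proton and tautomerise to the stilbene before it is trapped, which erases the stereocentre, or the still phenolic product may be oxidised a second time towards the benzofuran and oligomers. The fallback sets out from 10 and closes the ring without an oxidant. The benzyl ethers of 10 are removed with BCl3 and pentamethylbenzene (CH2Cl2, −78 °C) to give the stilbene bis-phenol (E)-4-[2-(5-bromo-2-hydroxy-4-methoxyphenyl)prop-1-en-1-yl]-2,6-dimethoxyphenol F1. A catalytic Brønsted acid (camphorsulfonic acid or TfOH, CH2Cl2, 0 °C to rt) protonates the alkene at the methyl-bearing carbon to the para-hydroxybenzylic cation, which the ring A hydroxyl captures in an intramolecular hydroalkoxylation to give the racemic trans compound rac-4-[(2RS,3RS)-5-bromo-6-methoxy-3-methyl-2,3-dihydro-1-benzofuran-2-yl]-2,6-dimethoxyphenol F2. Preparative chromatography on a chiral stationary phase then gives 14, where the route is rejoined; the price is half of the material.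

Step 8. The ortho-benzyloxyaryl group on the trisubstituted carbon may slow the hydrogenation or lower the facial selectivity. The fallback sets out from 10 and gives up asymmetric catalysis for resolution: hydrogenation with the achiral catalyst [Ir(cod)(PCy3)(py)]PF6 (H2, CH2Cl2, rt), which also spares the aryl bromide and the benzyl ethers, should give racemic 2-[2-(benzyloxy)-5-bromo-4-methoxyphenyl]-1-[4-(benzyloxy)-3,5-dimethoxyphenyl]propane F3, and separation of the enantiomers by preparative supercritical-fluid chromatography on a chiral phase returns to the route at 11.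

Step 7. Equilibration may leave too much Z alkene and 1,1-disubstituted alkene for crystallisation to give geometrically pure material, and any Z isomer carried on would give the wrong enantiomer in step 8. The fallback sets out from 7 and builds the alkene by olefination instead of elimination. Michaelis–Arbuzov reaction of 7 with triethyl phosphite (neat, 130 °C) gives diethyl [4-(benzyloxy)-3,5-dimethoxybenzyl]phosphonate F4. Horner–Wadsworth–Emmons reaction of its potassium salt (KOtBu, THF, 0 °C to rt) with ketone 3 forms the trisubstituted alkene under kinetic control, without the tertiary cation and so without the terminal alkene isomer, and returns to the route at 10.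

Further compounds
F1 | step 10 | (E)-4-[2-(5-bromo-2-hydroxy-4-methoxyphenyl)prop-1-en-1-yl]-2,6-dimethoxyphenol | C/C(=C\c1cc(OC)c(O)c(OC)c1)c1cc(Br)c(OC)cc1O
F2 | step 10 | rac-4-[(2RS,3RS)-5-bromo-6-methoxy-3-methyl-2,3-dihydro-1-benzofuran-2-yl]-2,6-dimethoxyphenol (racemate, trans; one enantiomer drawn) | Brc1cc2c(cc1OC)O[C@@H](c1cc(OC)c(O)c(OC)c1)[C@@H]2C
F3 | step 8 | racemic 2-[2-(benzyloxy)-5-bromo-4-methoxyphenyl]-1-[4-(benzyloxy)-3,5-dimethoxyphenyl]propane | CC(Cc1cc(OC)c(OCc2ccccc2)c(OC)c1)c1cc(Br)c(OC)cc1OCc1ccccc1
F4 | step 7 | diethyl [4-(benzyloxy)-3,5-dimethoxybenzyl]phosphonate | CCOP(=O)(Cc1cc(OC)c(OCc2ccccc2)c(OC)c1)OCC
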